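Amounts first: we charge G as a solid with none of it in solution, and D comes from what has left the solid, so we begin with how fast c(G) falls.

| flask | G | temperature | remark | time |
|---|---|---|---|---|
| alpha | 0.060 M | 5 °C | run made earlier |  |
| beta | 0.095 M | 22 °C | run made earlier |  |
| noon | 0.043 M |  | at 10 °C throughout | 6.0 h |
| autumn | 0.043 M |  | at 10 °C until 50 min, from then on at 35 °C | 3.0 h |

alpha run (percent of the G charged)

| time / h | D / % | G / % |
|---|---|---|
| 0.200 | 0.1 | 98.2 |
| 0.500 | 0 | 94.7 |
| 1.00 | 0.8 | 90.4 |
| 1.50 | 0.9 | 85.4 |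
| 2.00 | 1.0 | 81.9 |
| 3.00 | 2.6 | 75.3 |
| 4.00 | 3.7 | 68.5 |

beta run (percent of the G charged)

| time / min | D / % | G / % |
|---|---|---|
| 8.00 | 0 | 98.6 |
| 15.0 | 0 | 97.8 |
| 20.0 | 0 | 97.5 |
| 30.0 | 1.3 | 96.4 |
| 50.0 | 1.4 | 93.9 |
| 80.0 | 2.9 | 91.0 |
| 120 | 5.1 | 86.8 |

(standard deviation of a reading: 0.3 percentage points)

- as a solid, counted per litre of solution: G
- the earlier runs were read with a standard deviation of 0.3 percentage points
- what may be going on: G <-> Z; Q <-> X; Z <-> E; Z -> D; X -> D; Q -> L; Z <-> Q
- at the start none of G is in solution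
- what has only dissolved of G counts as not reacted

* the winner by amount of D, in percent of the G charged; "neither" if no more than 2 percentage points parts them (noon / autumn / neither)
* how much D is there at the end, in percent of the G charged: noon
* how much D is there at the end, in percent of the G charged: autumn

In the alpha run G lost 31.5% of its charge in 4.00 h, which is 0.00472 M h⁻¹. We call this amount of G leaving the solid per hour the feed. The beta run gives 0.00627 M h⁻¹. The charges stand in the ratio 1.58 and the feeds, read at two different temperatures, in the ratio 1.33, and we choose to carry the feed as a rate in M/h and not as a fraction of the charge. On our charge of 0.043 M it becomes 0.110 h⁻¹ from alpha and 0.146 h⁻¹ from beta, and we take feed times time as our estimated ceiling for D.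

In the first instants the solid feeds the solution while D stays within the scatter: beta still reads 0% at 20.0 min. For the middle we let D grow as the feed times the square of the time, divided by 2 and by a lag, and the last readings then give a lag of 17.0 h in alpha and 2.59 h in beta, shorter in the warmer run.

Now the end. Noon has the higher ceiling, 65.9%, but with alpha's lag we reckon D of about 11.6% for it, and we expect somewhat more at its 10 °C. Autumn has a ceiling of 43.7%. At 35 °C we assume a short lag, with dissolving as the rate-limiting step, and let D follow the beta feed through the 2.17 h after the change: about 31.6%. We commit to autumn.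

The forecast said 16% for noon, 30% for autumn and autumn as winner, on the ground of “saturation-limited dissolution”.

The flasks give 19.3% for noon and 34.9% for autumn, so the winner is autumn.

    G ⇌ Z, rate k1*(cs1 - [Z]) while solid is left; crystals form when [Z] > cs1 (solubility = 11.0 mM, k = 0.0112 min⁻¹)
    Q ⇌ X (K = 8.54, k = 0.00628 min⁻¹, Ea = 87.0 kJ mol⁻¹, ΔH = 29.0 kJ mol⁻¹)
    Z ⇌ E (K = 1.00, k = 0.0304 min⁻¹, Ea = 92.0 kJ mol⁻¹, ΔH = −39.0 kJ mol⁻¹)
    Z → D (k = 0.00416 min⁻¹, Ea = 87.0 kJ mol⁻¹)
    X → D (k = 0.00526 min⁻¹, Ea = 91.0 kJ mol⁻¹)
    Q → L (k = 0.00333 min⁻¹, Ea = 99.0 kJ mol⁻¹)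
    Z ⇌ Q (K = 1.27, k = 0.0135 min⁻¹, Ea = 83.0 kJ mol⁻¹, ΔH = −40.0 kJ mol⁻¹)
    (constants at 10 °C)

At 3.00 h autumn holds L 7.78% and Z 1.92% beside its D. Noon read at 4.00 h is the further flask: the feed from alpha reckons 44.0% of the charge out of the solid, and that flask has lost 46.8%, with G at 53.2% and D at 10.1%.

The data are calculated with constants of no real substance, noise included.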